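**Plan**

Numbering: C1 = CH–O-isobutyryl; C2, C3 = CH2; C4=C5 = ring olefin with C15H2OH on C4 (E by CIP, ring carbons C3 and C6 cis); C6 = lactone CH–O; C7 = ring-fusion CH carrying C11(=C13H2)–C12(=O); C8 = butenolide CH–O; C9=C10 = butenolide olefin; C14 = butenolide C=O.
Enabling feature: C1 is a carbinol carbon bonded to C10, the α-carbon of the O8–C14(=O)–C10=C9–C8 butenolide, so C1–C10 is the adduct of a C10 alkenyl metal and a C1 aldehyde; the butenolide, the trans-fused C6–O–C12 lactone and the C4=C5 olefin leave only C2–C3 free to rotate, so the ten-membered ring C1–C10 can be closed last at this bond.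
Retrosynthetic cuts: C15 O–Si and C1 O–acyl; C1–C10 (Ni/Cr ring closure); O6–C12 and O8–C14 (both lactones); C7–C8 (allylboration of an ynal); C11–C13 (Negishi coupling); C6–C7 (asymmetric alkynylation); C3–C4 (B-alkyl Suzuki coupling).
Forward order: C4/C5/C6/C15 iodobutenol + C1–C3 borane → C1–C6 enal → propiolate (C7, C11, C12) → CH2B (C13) → ynal (C8–C10, C14) → butenolide ring → α-methylene lactone ring → ten-membered ring → ester → desilylation.
Stereochemistry: C4=C5 from directed trans-hydroalumination/iodination and a stereoretentive coupling; C6 from the ProPhenol/zinc alkynylation; C7 and C8 from one chair allylboration (face chosen by 1,3-allylic strain at C6, syn relation by the cis CH2B group); C1 from the macrocyclic transition state of the ring closure.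

Key step: step 14

Assumption: (S,S)-ProPhenol is taken to be the ligand antipode that gives the 4R carbinol 10; should the sense be the opposite, (R,R)-ProPhenol is used.
Remark: atom labels C1–C15 in the Why lines refer to the target numbering. CIP descriptors change along the route with the substituents (C8 is S in the stannyl and iodo butenolides, R in 24–26) while the spatial arrangement stays that of the target.
Abbreviations: TBDPS = tert-butyldiphenylsilyl, TES = triethylsilyl, Bpin = 4,4,5,5-tetramethyl-1,3,2-dioxaborolan-2-yl, 9-BBN = 9-borabicyclo[3.3.1]nonane.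

**Route**

Step 1
Reactants: 1 2-butyne-1,4-diol
Product: 2 4-(TBDPSO)but-2-yn-1-ol
Conditions: 1 (3 equiv), NaH (1.0 equiv), THF, 0 °C; TBDPSCl (1.0 equiv), 0 → 23 °C
Reagents that add atoms: tert-butyl(chloro)diphenylsilane, CC(C)(C)[Si](Cl)(c1ccccc1)c1ccccc1
Why: Statistical mono-O-silylation of the monosodium alkoxide of a symmetrical diol used in excess (Williamson-type silyl ether formation) should stop at the mono ether, the surplus diol being removed with water.

Step 2
Reactants: 2 4-(TBDPSO)but-2-yn-1-ol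
Product: 4 (2Z)-4-(TBDPSO)-3-iodobut-2-en-1-ol, via cyclic alkenylalanate 3 (not isolated)
Conditions: NaAlH2(OCH2CH2OMe)2 (Red-Al, 1.5 equiv), THF, 0 °C; then I2 (1.5 equiv), −78 → 0 °C
Reagents that add atoms: iodine, [I][I]
Why: Hydroxyl-directed trans-hydroalumination of the propargylic alcohol puts hydride on C2 and aluminium on C3 of the butene chain inside a five-membered alanate, and iodinolysis of the C–Al bond with retention should give only the Z-iodide, in which the carbinol carbon (future C6) and iodine are cis.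

Step 3
Reactants: 5 3,3-dimethoxyprop-1-ene (acrolein dimethyl acetal); 4 (2Z)-4-(TBDPSO)-3-iodobut-2-en-1-ol
Product: 7 (2E)-3-(TBDPSOCH2)-6,6-dimethoxyhex-2-en-1-ol, via B-(3,3-dimethoxypropyl)-9-BBN 6 (not isolated)
Conditions: 5 (1.5 equiv), 9-BBN-H (1.5 equiv), THF, 0 → 23 °C; then 4, PdCl2(dppf) (5 mol %), AsPh3 (10 mol %), K3PO4 (3 M in H2O), DMF, 23 °C
Reagents that add atoms: none
Why: Anti-Markovnikov hydroboration of the terminal olefin followed by B-alkyl Suzuki–Miyaura coupling, which proceeds with retention at the alkenyl iodide, should join C3 to C4 and fix the trisubstituted olefin with C3 and C6 cis, while C1 is carried at the aldehyde oxidation level as its acetal.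

Step 4
Reactants: 7 (2E)-3-(TBDPSOCH2)-6,6-dimethoxyhex-2-en-1-ol
Product: 8 (2E)-3-(TBDPSOCH2)-6,6-dimethoxyhex-2-enal
Conditions: MnO2 (15 equiv), CH2Cl2, 23 °C
Reagents that add atoms: none
Why: MnO2 oxidises only the primary allylic alcohol (allylic alcohol oxidation) and should give the E enal without isomerisation or loss of the acetal and silyl ether.

Step 5
Reactants: 8 (2E)-3-(TBDPSOCH2)-6,6-dimethoxyhex-2-enal; 9 methyl prop-2-ynoate (methyl propiolate)
Product: 10 methyl (4R,5E)-6-(TBDPSOCH2)-4-hydroxy-9,9-dimethoxynon-5-en-2-ynoate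
Conditions: (S,S)-ProPhenol (20 mol %), Me2Zn (3 equiv), 9 (3 equiv), toluene, 4 °C; aqueous work-up
Reagents that add atoms: none
Why: Addition of the zinc alkynylide to the α,β-unsaturated aldehyde under the dinuclear catalyst formed from Me2Zn and ProPhenol (catalytic asymmetric alkynylation) should be 1,2-selective and set C6 by catalyst control, the ynoate staying intact for the next step.

Step 6
Reactants: 10 methyl (4R,5E)-6-(TBDPSOCH2)-4-hydroxy-9,9-dimethoxynon-5-en-2-ynoate
Product: 12 methyl (2Z,4R,5E)-6-(TBDPSOCH2)-4-hydroxy-2-iodo-9,9-dimethoxynona-2,5-dienoate, via cyclic alkenylalanate 11 (not isolated)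
Conditions: NaAlH2(OCH2CH2OMe)2 (2.0 equiv), THF, −78 °C; then I2 (2.5 equiv), −78 → −40 °C
Reagents that add atoms: iodine, [I][I]
Why: At −78 °C the aluminium alkoxide of the γ-hydroxy ynoate delivers hydride to C7 faster than the ester is reduced (hydroxyl-directed trans-hydroalumination, which is also the conjugate sense), and iodinolysis of the α-aluminated enoate with retention should give the 2Z iodide with C6 cis to iodine and trans to the ester, so that no lactone can form.

Step 7
Reactants: 12 methyl (2Z,4R,5E)-6-(TBDPSOCH2)-4-hydroxy-2-iodo-9,9-dimethoxynona-2,5-dienoate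
Product: 13 methyl (2Z,4R,5E)-6-(TBDPSOCH2)-2-iodo-9,9-dimethoxy-4-(TESO)nona-2,5-dienoate
Conditions: TESCl (1.5 equiv), imidazole (3 equiv), DMAP (cat.), CH2Cl2, 0 °C
Reagents that add atoms: chlorotriethylsilane, CC[Si](Cl)(CC)CC
Why: Silyl ether formation at the secondary allylic alcohol should be clean under non-acidic conditions that spare the acetal, and the bulky triethylsilyloxy group is the element that directs the C7 face in step 10.

Step 8
Reactants: 13 methyl (2Z,4R,5E)-6-(TBDPSOCH2)-2-iodo-9,9-dimethoxy-4-(TESO)nona-2,5-dienoate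
Product: 14 methyl (2E,4R,5E)-6-(TBDPSOCH2)-9,9-dimethoxy-2-(BpinCH2)-4-(TESO)nona-2,5-dienoate
Conditions: IZnCH2Bpin (2.5 equiv; from ICH2Bpin and Zn dust, THF, 23 °C), Pd(PPh3)4 (5 mol %), THF, 23 → 40 °C
Reagents that add atoms: (pinacolatoboryl)methylzinc iodide, I[Zn]CB1OC(C)(C)C(C)(C)O1, made from 2-(iodomethyl)-4,4,5,5-tetramethyl-1,3,2-dioxaborolane, ICB1OC(C)(C)C(C)(C)O1
Why: Negishi cross-coupling of the electron-poor alkenyl iodide with the borylmethylzinc reagent proceeds with retention of olefin geometry and should give the 2-alkoxycarbonyl allylboronate in which C6 is cis to CH2B.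

Step 9
Reactants: 15 methyl 4-hydroxybut-2-ynoate
Product: 16 methyl 4-oxobut-2-ynoate
Conditions: Dess–Martin periodinane (1.2 equiv), CH2Cl2, 0 → 23 °C; filtered through Celite, solution used at once
Reagents that add atoms: none
Why: Dess–Martin oxidation of the primary propargylic alcohol should give the ynal under neutral, anhydrous conditions, and the sensitive aldehyde is not stored.

Step 10
Reactants: 14 methyl (2E,4R,5E)-6-(TBDPSOCH2)-9,9-dimethoxy-2-(BpinCH2)-4-(TESO)nona-2,5-dienoate; 16 methyl 4-oxobut-2-ynoate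
Product: 17 dimethyl (4S,5R)-5-[(1R,2E)-3-(TBDPSOCH2)-6,6-dimethoxy-1-(TESO)hex-2-en-1-yl]-4-hydroxy-6-methylidenehept-2-ynedioate
Conditions: 16 (2 equiv), toluene, 4 Å MS, 23 → 45 °C; triethanolamine/aqueous work-up
Reagents that add atoms: none
Why: Allylboration through a closed six-membered chair, the reaction type established for 2-alkoxycarbonyl allylboronates: the C6 substituent, cis to CH2B, sits axial so that O8 and C6 come out syn, and 1,3-allylic strain with the CH2B group holds H6 in the alkene plane so that the aldehyde should add to the C7 face remote from the triethylsilyloxy group, which together give the target arrangement at C7 and C8 (5R and 4S in 17 by priority change), while the very electrophilic ynal offsets the low nucleophilicity of the ester-substituted boronate.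

Step 11
Reactants: 17 dimethyl (4S,5R)-5-[(1R,2E)-3-(TBDPSOCH2)-6,6-dimethoxy-1-(TESO)hex-2-en-1-yl]-4-hydroxy-6-methylidenehept-2-ynedioate
Product: 19 methyl (3R,4R,5E)-6-(TBDPSOCH2)-9,9-dimethoxy-2-methylidene-3-[(2S)-5-oxo-4-(tributylstannyl)-2,5-dihydrofuran-2-yl]-4-(TESO)non-5-enoate, via open-chain stannyl hydroxy enoate 18 (not isolated)
Conditions: Bu3SnH (1.2 equiv, slow addition), PdCl2(PPh3)2 (3 mol %), THF, 0 → 23 °C
Reagents that add atoms: tributyltin hydride, CCCC[SnH](CCCC)CCCC
Why: Palladium-catalysed syn-hydrostannation of the ynoate places tin α to the ester and hydrogen on C9, so that in 18 the C8 hydroxyl is cis to the ester and should close at once to the α-stannyl butenolide with retention at C8, the acrylate and the other olefins being unreactive toward the tin hydride under palladium catalysis.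

Step 12
Reactants: 19 methyl (3R,4R,5E)-6-(TBDPSOCH2)-9,9-dimethoxy-2-methylidene-3-[(2S)-5-oxo-4-(tributylstannyl)-2,5-dihydrofuran-2-yl]-4-(TESO)non-5-enoate
Product: 20 methyl (3R,4R,5E)-6-(TBDPSOCH2)-3-[(2S)-4-iodo-5-oxo-2,5-dihydrofuran-2-yl]-9,9-dimethoxy-2-methylidene-4-(TESO)non-5-enoate
Conditions: I2 (1.1 equiv), CH2Cl2, 0 °C; aq Na2S2O3 work-up
Reagents that add atoms: iodine, [I][I]
Why: Iododestannylation (ipso substitution of the alkenylstannane with retention) should give the α-iodobutenolide quickly at 0 °C, conditions under which iodine does not add to the electron-poor or trisubstituted olefins.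

Step 13
Reactants: 20 methyl (3R,4R,5E)-6-(TBDPSOCH2)-3-[(2S)-4-iodo-5-oxo-2,5-dihydrofuran-2-yl]-9,9-dimethoxy-2-methylidene-4-(TESO)non-5-enoate
Product: 22 (4E)-4-(TBDPSOCH2)-5-[(2R,3S)-3-[(2S)-4-iodo-5-oxo-2,5-dihydrofuran-2-yl]-4-methylidene-5-oxooxolan-2-yl]pent-4-enal, via hydroxy ester aldehyde 21 (not isolated)
Conditions: TsOH·H2O (0.3 equiv), acetone–H2O (10:1), 23 °C; then solvent exchange to CH2Cl2, 23 °C
Reagents that add atoms: water, O
Why: Aqueous acid hydrolyses the dimethyl acetal to the C1 aldehyde and cleaves the triethylsilyl ether, and the freed C6 hydroxyl, γ to the acrylate ester, should lactonise (acid-catalysed transesterification) to the trans-disubstituted α-methylene-γ-butyrolactone without touching a stereocentre, the primary TBDPS ether and the alkenyl iodide being stable to these conditions.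

Step 14
Reactants: 22 (4E)-4-(TBDPSOCH2)-5-[(2R,3S)-3-[(2S)-4-iodo-5-oxo-2,5-dihydrofuran-2-yl]-4-methylidene-5-oxooxolan-2-yl]pent-4-enal
Product: 24 (1S,6R,7S,8R)-15-O-TBDPS-1-O-deisobutyryl-26 (ten-membered carbinol), via alkenylchromium species 23 (not isolated)
Conditions: CrCl2 (10 equiv), NiCl2 (0.1 equiv), degassed DMSO, 23 °C, syringe-pump addition of 22 to 2 mM
Reagents that add atoms: none
Why: Zerovalent nickel, formed from NiCl2 by CrCl2, inserts into the C10–I bond of the α-iodobutenolide, the alkenylnickel transmetallates to trivalent chromium, and the alkenylchromium 23 adds to the C1 aldehyde (intramolecular Nozaki–Hiyama–Kishi reaction, closest to known Ni/Cr closures of medium rings from alkenyl iodides and aldehydes, α-iodo enoates included). The ten-membered carbocycle closes in a 10-exo-trig mode on the carbonyl; the butenolide, the trans-fused α-methylene lactone and the C4=C5 olefin (C3 and C6 cis) freeze every ring bond except C2–C3, so the chain ends are held close and high dilution suffices. The new C1 stereocentre is controlled by the macrocyclic transition state: the tether should hold the aldehyde over the butenolide face that carries C7 while the solvated chromium departs toward the open face, which corresponds to the 1S carbinol. The step needs chemoselectivity for the C–I bond over two Michael acceptors, the allylic lactone C–O bond and the epimerisable C8–H, and the neutral, non-nucleophilic Ni/Cr medium together with the fast insertion of nickel into the electron-poor alkenyl iodide should secure it.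

Step 15
Reactants: 24 (1S,6R,7S,8R)-15-O-TBDPS-1-O-deisobutyryl-26
Product: 25 (1S,6R,7S,8R)-15-O-TBDPS-26
Conditions: (i-PrCO)2O (3 equiv), DMAP (0.2 equiv), pyridine, CH2Cl2, 0 °C
Reagents that add atoms: 2-methylpropanoic anhydride (isobutyric anhydride), CC(C)C(=O)OC(=O)C(C)C
Why: DMAP-catalysed acylation of the secondary allylic alcohol with the anhydride (esterification with retention at C1) should proceed at 0 °C in pyridine, mild enough to leave the α-methylene lactone and the C8 stereocentre of the butenolide untouched.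

Step 16
Reactants: 25 (1S,6R,7S,8R)-15-O-TBDPS-26
Product: 26 the target, (1S,6R,7S,8R,4E)-1-isobutyryloxy-15-hydroxy dilactone
Conditions: HF·pyridine, pyridine, THF, 0 → 23 °C
Reagents that add atoms: none
Why: Fluoride-mediated cleavage of the primary silyl ether with buffered HF·pyridine (desilylation) should free the C15 alcohol without acyl migration, lactone opening or conjugate addition, which completes the target.

**Compound list**

1 | 2-butyne-1,4-diol | OCC#CCO | starting material
2 | 4-[(tert-butyldiphenylsilyl)oxy]but-2-yn-1-ol | OCC#CCO[Si](c1ccccc1)(c1ccccc1)C(C)(C)C | intermediate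
3 | sodium cyclic alkenylalanate from 2 (five-membered 1,2-oxaaluminole ate complex, Al on C3 of the butene chain, two 2-methoxyethoxy groups on Al; not isolated) | [Na+].COCCO[Al-]1(OCCOC)OCC=C1CO[Si](c1ccccc1)(c1ccccc1)C(C)(C)C | intermediate
4 | (2Z)-4-[(tert-butyldiphenylsilyl)oxy]-3-iodobut-2-en-1-ol | OC/C=C(\I)CO[Si](c1ccccc1)(c1ccccc1)C(C)(C)C | intermediate
5 | 3,3-dimethoxyprop-1-ene (acrolein dimethyl acetal) | C=CC(OC)OC | starting material
6 | 9-(3,3-dimethoxypropyl)-9-borabicyclo[3.3.1]nonane (not isolated) | COC(OC)CCB1C2CCCC1CCC2 | intermediate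
7 | (2E)-3-{[(tert-butyldiphenylsilyl)oxy]methyl}-6,6-dimethoxyhex-2-en-1-ol | OC/C=C(/CO[Si](c1ccccc1)(c1ccccc1)C(C)(C)C)CCC(OC)OC | intermediate
8 | (2E)-3-{[(tert-butyldiphenylsilyl)oxy]methyl}-6,6-dimethoxyhex-2-enal | O=C/C=C(/CO[Si](c1ccccc1)(c1ccccc1)C(C)(C)C)CCC(OC)OC | intermediate
9 | methyl prop-2-ynoate (methyl propiolate) | C#CC(=O)OC | starting material
10 | methyl (4R,5E)-6-{[(tert-butyldiphenylsilyl)oxy]methyl}-4-hydroxy-9,9-dimethoxynon-5-en-2-ynoate | COC(=O)C#C[C@H](O)/C=C(/CO[Si](c1ccccc1)(c1ccccc1)C(C)(C)C)CCC(OC)OC | intermediate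
11 | sodium cyclic alkenylalanate from 10 (1,2-oxaaluminole ate complex, Al on the ester α-carbon, ring oxygen from the C4 hydroxyl; not isolated) | [Na+].COCCO[Al-]1(OCCOC)O[C@H](/C=C(/CO[Si](c2ccccc2)(c2ccccc2)C(C)(C)C)CCC(OC)OC)C=C1C(=O)OC | intermediate
12 | methyl (2Z,4R,5E)-6-{[(tert-butyldiphenylsilyl)oxy]methyl}-4-hydroxy-2-iodo-9,9-dimethoxynona-2,5-dienoate | COC(=O)/C(I)=C/[C@H](O)/C=C(/CO[Si](c1ccccc1)(c1ccccc1)C(C)(C)C)CCC(OC)OC | intermediate
13 | methyl (2Z,4R,5E)-6-{[(tert-butyldiphenylsilyl)oxy]methyl}-2-iodo-9,9-dimethoxy-4-[(triethylsilyl)oxy]nona-2,5-dienoate | COC(=O)/C(I)=C/[C@H](O[Si](CC)(CC)CC)/C=C(/CO[Si](c1ccccc1)(c1ccccc1)C(C)(C)C)CCC(OC)OC | intermediate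
14 | methyl (2E,4R,5E)-6-{[(tert-butyldiphenylsilyl)oxy]methyl}-9,9-dimethoxy-2-[(4,4,5,5-tetramethyl-1,3,2-dioxaborolan-2-yl)methyl]-4-[(triethylsilyl)oxy]nona-2,5-dienoate | COC(=O)/C(CB1OC(C)(C)C(C)(C)O1)=C/[C@H](O[Si](CC)(CC)CC)/C=C(/CO[Si](c1ccccc1)(c1ccccc1)C(C)(C)C)CCC(OC)OC | intermediate
15 | methyl 4-hydroxybut-2-ynoate | OCC#CC(=O)OC | starting material
16 | methyl 4-oxobut-2-ynoate | O=CC#CC(=O)OC | intermediate
17 | dimethyl (4S,5R)-5-[(1R,2E)-3-{[(tert-butyldiphenylsilyl)oxy]methyl}-6,6-dimethoxy-1-[(triethylsilyl)oxy]hex-2-en-1-yl]-4-hydroxy-6-methylidenehept-2-ynedioate | COC(=O)C#C[C@@H](O)[C@@H](C(=C)C(=O)OC)[C@H](O[Si](CC)(CC)CC)/C=C(/CO[Si](c1ccccc1)(c1ccccc1)C(C)(C)C)CCC(OC)OC | intermediate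
18 | dimethyl (2E,4S,5R)-5-[(1R,2E)-3-{[(tert-butyldiphenylsilyl)oxy]methyl}-6,6-dimethoxy-1-[(triethylsilyl)oxy]hex-2-en-1-yl]-4-hydroxy-6-methylidene-2-(tributylstannyl)hept-2-enedioate (not isolated) | COC(=O)/C([Sn](CCCC)(CCCC)CCCC)=C\[C@@H](O)[C@@H](C(=C)C(=O)OC)[C@H](O[Si](CC)(CC)CC)/C=C(/CO[Si](c1ccccc1)(c1ccccc1)C(C)(C)C)CCC(OC)OC | intermediate
19 | methyl (3R,4R,5E)-6-{[(tert-butyldiphenylsilyl)oxy]methyl}-9,9-dimethoxy-2-methylidene-3-[(2S)-5-oxo-4-(tributylstannyl)-2,5-dihydrofuran-2-yl]-4-[(triethylsilyl)oxy]non-5-enoate | CCCC[Sn](CCCC)(CCCC)C1=C[C@@H](OC1=O)[C@@H](C(=C)C(=O)OC)[C@H](O[Si](CC)(CC)CC)/C=C(/CO[Si](c1ccccc1)(c1ccccc1)C(C)(C)C)CCC(OC)OC | intermediate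
20 | methyl (3R,4R,5E)-6-{[(tert-butyldiphenylsilyl)oxy]methyl}-3-[(2S)-4-iodo-5-oxo-2,5-dihydrofuran-2-yl]-9,9-dimethoxy-2-methylidene-4-[(triethylsilyl)oxy]non-5-enoate | IC1=C[C@@H](OC1=O)[C@@H](C(=C)C(=O)OC)[C@H](O[Si](CC)(CC)CC)/C=C(/CO[Si](c1ccccc1)(c1ccccc1)C(C)(C)C)CCC(OC)OC | intermediate
21 | methyl (3S,4R,5E)-6-{[(tert-butyldiphenylsilyl)oxy]methyl}-4-hydroxy-3-[(2S)-4-iodo-5-oxo-2,5-dihydrofuran-2-yl]-2-methylidene-9-oxonon-5-enoate (not isolated) | IC1=C[C@@H](OC1=O)[C@@H](C(=C)C(=O)OC)[C@H](O)/C=C(/CO[Si](c1ccccc1)(c1ccccc1)C(C)(C)C)CCC=O | intermediate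
22 | (4E)-4-{[(tert-butyldiphenylsilyl)oxy]methyl}-5-[(2R,3S)-3-[(2S)-4-iodo-5-oxo-2,5-dihydrofuran-2-yl]-4-methylidene-5-oxooxolan-2-yl]pent-4-enal | IC1=C[C@@H](OC1=O)[C@H]2C(=C)C(=O)O[C@@H]2/C=C(/CO[Si](c3ccccc3)(c3ccccc3)C(C)(C)C)CCC=O | intermediate
23 | alkenylchromium species: trivalent chromium dichloride σ-bonded to C10 of the butenolide of 22, aldehyde intact (not isolated) | Cl[Cr](Cl)C1=C[C@@H](OC1=O)[C@H]2C(=C)C(=O)O[C@@H]2/C=C(/CO[Si](c3ccccc3)(c3ccccc3)C(C)(C)C)CCC=O | intermediate
24 | (1S,6R,7S,8R)-macrocyclic C1 alcohol: the 15-O-TBDPS ether of the 1-de-isobutyryl target | C=C1C(=O)O[C@@H]2/C=C(/CO[Si](c4ccccc4)(c4ccccc4)C(C)(C)C)CC[C@H](O)C3=C[C@@H](OC3=O)[C@@H]12 | intermediate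
25 | (1S,6R,7S,8R)-15-O-TBDPS ether of the target (C1 isobutyrate) | C=C1C(=O)O[C@@H]2/C=C(/CO[Si](c4ccccc4)(c4ccccc4)C(C)(C)C)CC[C@H](OC(=O)C(C)C)C3=C[C@@H](OC3=O)[C@@H]12 | intermediate
26 | CNP0322767.4, (1S,6R,7S,8R,4E)-configured dilactone with C1 isobutyrate and C15 alcohol | C=C1C(=O)O[C@@H]2/C=C(/CO)CC[C@H](OC(=O)C(C)C)C3=C[C@@H](OC3=O)[C@@H]12 | target

**Step count and risks**

Total steps: 16. Longest linear sequence: 15 steps (1 → 26 through steps 1–8 and 10–16; step 9 is the side branch to 16).

Steps most likely to fail, in order of risk: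

Step 10, the allylboration. The ester-deactivated boronate with its axial C6 substituent may add too slowly. At the higher temperature then needed, the facial preference at C7 may erode and the ynal may polymerise. The fallback replaces the allylboronate by an allylindium. Setting out from 13, Stille coupling with Bu3SnCH2OH (Pd(PPh3)4, toluene, 80 °C) would give the allylic alcohol methyl (2E,4R,5E)-6-(TBDPSOCH2)-2-(hydroxymethyl)-9,9-dimethoxy-4-(TESO)nona-2,5-dienoate F1. Appel bromination (CBr4, PPh3, CH2Cl2, 0 °C) would give the allylic bromide methyl (2Z,4R,5E)-2-(bromomethyl)-6-(TBDPSOCH2)-9,9-dimethoxy-4-(TESO)nona-2,5-dienoate F2. Barbier allylation of 16 with F2 and indium powder in THF–H2O at 23 °C comes back to the route at 17. (Z)-2-(Bromomethyl)alk-2-enoates add in this reaction type through the same kind of chair with syn selectivity. The detour also avoids step 8.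

Step 14, the Ni/Cr ring closure. The aldehyde may be attacked on its other face, or closure may be slow enough for protodeiodination to compete. The fallback changes how the C1 ester is made. Setting out from 22, the same closure would then deliver the 1R carbinol (1R,6R,7S,8R)-epimer of 24 F3. Instead of direct acylation it would be esterified with inversion at C1 by a Mitsunobu reaction (2-methylpropanoic acid, PPh3, DIAD, toluene, 0 °C), which comes back to the route at 25.

Step 5, the asymmetric alkynylation. The hindered β,β-disubstituted enal may react slowly and with incomplete enantioface discrimination. The wrong enantiomeric series would then be carried through every later substrate-controlled step. The fallback sets C6 by asymmetric reduction instead of asymmetric addition. Setting out from 10 of insufficient enantiomeric purity, MnO2 oxidation (CH2Cl2, 23 °C) would give the ynone methyl (5E)-6-(TBDPSOCH2)-9,9-dimethoxy-4-oxonon-5-en-2-ynoate F4. Corey–Bakshi–Shibata reduction (the 2-methyl-CBS-oxazaborolidine antipode that gives 4R, catecholborane, toluene, −78 °C), in which the alkynyl group acts as the small substituent, comes back to the route at 10.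

Further compounds
F1 | step 10 | methyl (2E,4R,5E)-6-{[(tert-butyldiphenylsilyl)oxy]methyl}-2-(hydroxymethyl)-9,9-dimethoxy-4-[(triethylsilyl)oxy]nona-2,5-dienoate | COC(=O)/C(CO)=C/[C@H](O[Si](CC)(CC)CC)/C=C(/CO[Si](c1ccccc1)(c1ccccc1)C(C)(C)C)CCC(OC)OC
F2 | step 10 | methyl (2Z,4R,5E)-2-(bromomethyl)-6-{[(tert-butyldiphenylsilyl)oxy]methyl}-9,9-dimethoxy-4-[(triethylsilyl)oxy]nona-2,5-dienoate | COC(=O)/C(CBr)=C/[C@H](O[Si](CC)(CC)CC)/C=C(/CO[Si](c1ccccc1)(c1ccccc1)C(C)(C)C)CCC(OC)OC
F3 | step 14 | (1R,6R,7S,8R)-macrocyclic C1 alcohol, the C1 epimer of 24 | C=C1C(=O)O[C@@H]2/C=C(/CO[Si](c4ccccc4)(c4ccccc4)C(C)(C)C)CC[C@@H](O)C3=C[C@@H](OC3=O)[C@@H]12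
F4 | step 5 | methyl (5E)-6-{[(tert-butyldiphenylsilyl)oxy]methyl}-9,9-dimethoxy-4-oxonon-5-en-2-ynoate | COC(=O)C#CC(=O)/C=C(/CO[Si](c1ccccc1)(c1ccccc1)C(C)(C)C)CCC(OC)OC
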